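**Retrosynthetic overview**
1. C10–O ester: made last by Mitsunobu inversion of an (R)-α-ketol with unprotected caffeic acid; the ketol comes from Shi epoxidation of the Z-silyl enol ether of the C9 ethyl ketone.
2. Lactone (ring B): oxidation of a 2-ethoxy-3,6-dihydropyran acetal and shift of the alkene into conjugation; the C6 acetate comes from Mitsunobu inversion of a threo carbinol.
3. C5–C6 bond, both carbinol stereocentres and the six-membered ring in one step: allylboration of a cyclopropanecarbaldehyde with a racemic cyclic γ-alkoxyallylboronate, resolved during the coupling by a chiral phosphoric acid (new step).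
4. Cyclopropane (ring A): cinchona-catalysed ammonium-ylide cyclopropanation of ethyl vinyl ketone with a bromo Weinreb amide, which sets C7 and C8 from achiral materials.
5. Ring order: ring A (step 1), dihydropyran (steps 3 and 4), lactone ring B (step 6).

Assumption and labels: all numbered starting materials and the named organocatalysts are taken as catalogue items. Atom labels used below: C1 lactone C=O, C5 ring CH–O, C6 CH–OAc, C7/C8 cyclopropane CH, C9 ketone, C10 CH–O, C11 CH3.

**Step 1**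
Reactants: 1 2-bromo-N-methoxy-N-methylacetamide; 2 pent-1-en-3-one (ethyl vinyl ketone, 1.5 equiv)
Product: 3 (1S,2S)-N-methoxy-N-methyl-2-propanoylcyclopropane-1-carboxamide
Conditions: 9-O-methylquinine (20 mol %), Cs2CO3 (1.3 equiv), MeCN, 80 °C, slow addition of 1
Reagents that add atoms: none
Why: Organocatalytic ammonium-ylide cyclopropanation (Michael-initiated ring closure): the quinuclidine nitrogen is alkylated by 1, Cs2CO3 gives the amide-stabilised ylide, this adds to the enone inside the alkaloid pocket and the enolate closes 3-exo-tet with loss of the amine, giving the trans ring and both C7 and C8 from achiral materials (the quinidine-derived pseudo-enantiomer gives the antipode, so the sense is checked on the first run).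

**Step 2**
Reactants: 3
Product: 5 (1S,2S)-2-propanoylcyclopropane-1-carbaldehyde, via lithium enolate 4 (not isolated)
Conditions: LiN(SiMe3)2 (1.05 equiv), THF, −78 °C; then i-Bu2AlH (1.2 equiv), −78 °C; aq. KNaC4H4O6 work-up; used crude
Reagents that add atoms: none
Why: Weinreb amide reduction under enolate protection: only the ethyl CH2 is acidic enough to be deprotonated, the enolate is inert to hydride, and the amide is reduced only to the aldehyde level that is released, together with the ketone, on the aqueous quench; no stereocentre is touched.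

**Step 3**
Reactants: 6 (E)-3-(4,4,5,5-tetramethyl-1,3,2-dioxaborolan-2-yl)prop-2-enal; 7 ethyl vinyl ether
Product: 8 racemic cis-2-ethoxy-4-(4,4,5,5-tetramethyl-1,3,2-dioxaborolan-2-yl)-3,4-dihydro-2H-pyran
Conditions: tris(6,6,7,7,8,8,8-heptafluoro-2,2-dimethyloctane-3,5-dionato)ytterbium (5 mol %), neat 7 (10 equiv), rt
Reagents that add atoms: none
Why: Lewis-acid-catalysed inverse-electron-demand oxa-Diels–Alder reaction of the electron-poor 1-oxadiene with the enol ether; endo addition gives the cis 2,4-relationship, and the racemate is wanted because step 4 selects one enantiomer.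

**Step 4**
Reactants: 5; 8 (2.5 equiv)
Product: 10 1-[(1S,2S)-2-{(R)-[(2R,6S)-6-ethoxy-5,6-dihydro-2H-pyran-2-yl](hydroxy)methyl}cyclopropyl]propan-1-one, via pinacol borate 9 (not isolated)
Conditions: (S)-3,3'-bis(2,4,6-triisopropylphenyl)-1,1'-binaphthyl-2,2'-diyl hydrogen phosphate ((S)-TRIP, 10 mol %), 4 Å MS, toluene, −30 °C, 48 h; then aq. NaHCO3; chromatography on Et3N-deactivated silica
Reagents that add atoms: none
Why: Proposed new method: a chiral phosphoric acid-catalysed allylboration that resolves a racemic cyclic γ-alkoxyallylboronate while it couples; the acid hydrogen-bonds to a pinacol oxygen and, through its phosphoryl oxygen, to the formyl hydrogen, lowering the closed chair transition state so that it runs at −30 °C, where the uncatalysed reaction (which needs about 40 °C or more) is silent; allyl transfer is suprafacial, so each enantiomer of 8 can deliver only one aldehyde face, and the catalyst's face preference (Si face expected with (S)-TRIP by extension of the model for allyl pinacolboronate, to be confirmed, the (R)-acid being the alternative) selects (2S,4S)-8; the chair with the aldehyde substituent equatorial and the ring oxygen axial (a Z-type γ-substituent) gives the syn (threo) pair, C5 (R) and C6 (R), and the aldehyde reacts far faster than the ketone; the closest known reactions are the thermal allylboration of this class of cyclic boronate and the phosphoric acid-catalysed allylboration of aldehydes, including kinetic resolutions of racemic α-substituted allylboronates.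

**Step 5**
Reactants: 10
Product: 11 (S)-[(2R,6S)-6-ethoxy-5,6-dihydro-2H-pyran-2-yl][(1S,2S)-2-propanoylcyclopropyl]methyl acetate
Conditions: PPh3 (2 equiv), DIAD (2 equiv), AcOH (2 equiv), toluene–THF, 0 °C to rt
Reagents that add atoms: acetic acid, CC(=O)O
Why: Mitsunobu reaction: SN2 attack of acetate on the oxyphosphonium inverts the threo carbinol to the required (S) erythro C6 and installs the acetate in the same operation; the acyl-substituted cyclopropane and the β-oxygen disfavour ionisation.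

**Step 6**
Reactants: 11
Product: 14 (S)-[(2R)-6-oxo-3,6-dihydro-2H-pyran-2-yl][(1S,2S)-2-propanoylcyclopropyl]methyl acetate, via lactol 12 (not isolated), via deconjugated lactone 13 (not isolated)
Conditions: CrO3, H2SO4, H2O, acetone, 0 °C; extractive work-up; then DBU (0.2 equiv), CH2Cl2, rt
Reagents that add atoms: water, O
Why: Jones oxidation followed by base isomerisation: aqueous acid opens the mixed acetal to lactol 12, chromic acid oxidises it at once to the β,γ-unsaturated lactone 13, and catalytic DBU moves the alkene into conjugation through the dienolate; no stereocentre is touched.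

**Step 7**
Reactants: 14
Product: 15 (S)-{(1S,2S)-2-[(Z)-1-(tert-butyldimethylsilyloxy)prop-1-en-1-yl]cyclopropyl}[(2R)-6-oxo-3,6-dihydro-2H-pyran-2-yl]methyl acetate
Conditions: TBSOTf (1.15 equiv), Et3N (1.5 equiv), CH2Cl2, −78 to 0 °C
Reagents that add atoms: tert-butyldimethylsilyl trifluoromethanesulfonate, CC(C)(C)[Si](C)(C)OS(=O)(=O)C(F)(F)F
Why: Soft enolisation (silyl triflate and amine): only the ethyl CH2 of the ketone can enolise (the ring methine would give an alkylidenecyclopropane, and the lactone and acetate are far less basic), and allylic strain gives the Z-enol ether.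

**Step 8**
Reactants: 15
Product: 17 (S)-{(1S,2S)-2-[(R)-2-hydroxypropanoyl]cyclopropyl}[(2R)-6-oxo-3,6-dihydro-2H-pyran-2-yl]methyl acetate, via silyloxy epoxide 16 (not isolated)
Conditions: D-fructose-derived Shi ketone (0.3 equiv), KHSO5 (as Oxone), K2CO3 buffer (pH 9–10), Bu4NHSO4, MeCN–CH2(OMe)2–H2O, 0 °C, 1 h; then Et3N·3HF, MeCN, 0 °C
Reagents that add atoms: potassium peroxymonosulfate, [K+].[O-]S(=O)(=O)OO
Why: Shi asymmetric epoxidation (Rubottom-type oxidation): the chiral dioxirane attacks the electron-rich Z-enol ether and not the electron-poor lactone alkene, through the spiro transition state that places oxygen on the face giving (R) at C10 (same sense as for trans-β-methylstyrene), and fluoride collapses 16 to the ketol.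

**Step 9**
Reactants: 17; 18 (E)-3-(3,4-dihydroxyphenyl)prop-2-enoic acid (caffeic acid, 1.5 equiv)
Product: 19 (S)-1-[(1S,2S)-2-{(S)-acetoxy[(2R)-6-oxo-3,6-dihydro-2H-pyran-2-yl]methyl}cyclopropyl]-1-oxopropan-2-yl (E)-3-(3,4-dihydroxyphenyl)prop-2-enoate
Conditions: PPh3 (1.5 equiv), DIAD (1.5 equiv), THF, 0 °C to rt
Reagents that add atoms: none
Why: Mitsunobu esterification: the carboxylic acid (pKa about 4.5) is the only pronucleophile acidic enough to be engaged, so the free catechol is tolerated, and SN2 attack at the activated α-keto carbinol inverts C10 from R to S.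

**Compound list**
1 | 2-bromo-N-methoxy-N-methylacetamide | BrCC(=O)N(C)OC | starting material
2 | pent-1-en-3-one | C=CC(=O)CC | starting material
3 | (1S,2S)-N-methoxy-N-methyl-2-propanoylcyclopropane-1-carboxamide | CCC(=O)[C@H]1C[C@@H]1C(=O)N(C)OC | intermediate
4 | lithium (Z)-1-{(1S,2S)-2-[methoxy(methyl)carbamoyl]cyclopropyl}prop-1-en-1-olate | [Li+].C/C=C(\[O-])[C@H]1C[C@@H]1C(=O)N(C)OC | intermediate
5 | (1S,2S)-2-propanoylcyclopropane-1-carbaldehyde | CCC(=O)[C@H]1C[C@@H]1C=O | intermediate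
6 | (E)-3-(4,4,5,5-tetramethyl-1,3,2-dioxaborolan-2-yl)prop-2-enal | O=C/C=C/B1OC(C)(C)C(C)(C)O1 | starting material
7 | ethyl vinyl ether | C=COCC | starting material
8 | cis-2-ethoxy-4-(4,4,5,5-tetramethyl-1,3,2-dioxaborolan-2-yl)-3,4-dihydro-2H-pyran, racemic (drawn as the (2S,4S) enantiomer that reacts in step 4) | CCO[C@@H]1C[C@H](B2OC(C)(C)C(C)(C)O2)C=CO1 | intermediate
9 | 2-{(R)-[(2R,6S)-6-ethoxy-5,6-dihydro-2H-pyran-2-yl][(1S,2S)-2-propanoylcyclopropyl]methoxy}-4,4,5,5-tetramethyl-1,3,2-dioxaborolane | CC1(C)OB(O[C@H]([C@H]2C[C@@H]2C(=O)CC)[C@H]2C=CC[C@@H](OCC)O2)OC1(C)C | intermediate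
10 | 1-[(1S,2S)-2-{(R)-[(2R,6S)-6-ethoxy-5,6-dihydro-2H-pyran-2-yl](hydroxy)methyl}cyclopropyl]propan-1-one | O[C@H]([C@H]1C[C@@H]1C(=O)CC)[C@H]1C=CC[C@@H](OCC)O1 | intermediate
11 | (S)-[(2R,6S)-6-ethoxy-5,6-dihydro-2H-pyran-2-yl][(1S,2S)-2-propanoylcyclopropyl]methyl acetate | CC(=O)O[C@@H]([C@H]1C[C@@H]1C(=O)CC)[C@H]1C=CC[C@@H](OCC)O1 | intermediate
12 | (S)-[(2R)-6-hydroxy-5,6-dihydro-2H-pyran-2-yl][(1S,2S)-2-propanoylcyclopropyl]methyl acetate (lactol, anomer mixture) | CC(=O)O[C@@H]([C@H]1C[C@@H]1C(=O)CC)[C@H]1C=CCC(O)O1 | intermediate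
13 | (S)-[(2R)-6-oxo-5,6-dihydro-2H-pyran-2-yl][(1S,2S)-2-propanoylcyclopropyl]methyl acetate (β,γ-unsaturated lactone) | CC(=O)O[C@@H]([C@H]1C[C@@H]1C(=O)CC)[C@H]1C=CCC(=O)O1 | intermediate
14 | (S)-[(2R)-6-oxo-3,6-dihydro-2H-pyran-2-yl][(1S,2S)-2-propanoylcyclopropyl]methyl acetate (conjugated lactone) | CC(=O)O[C@@H]([C@H]1C[C@@H]1C(=O)CC)[C@H]1CC=CC(=O)O1 | intermediate
15 | (S)-{(1S,2S)-2-[(Z)-1-(tert-butyldimethylsilyloxy)prop-1-en-1-yl]cyclopropyl}[(2R)-6-oxo-3,6-dihydro-2H-pyran-2-yl]methyl acetate | CC(=O)O[C@@H]([C@H]1C[C@@H]1/C(O[Si](C)(C)C(C)(C)C)=C/C)[C@H]1CC=CC(=O)O1 | intermediate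
16 | (S)-{(1S,2S)-2-[(2S,3R)-2-(tert-butyldimethylsilyloxy)-3-methyloxiran-2-yl]cyclopropyl}[(2R)-6-oxo-3,6-dihydro-2H-pyran-2-yl]methyl acetate | CC(=O)O[C@@H]([C@H]1C[C@@H]1[C@@]2(O[Si](C)(C)C(C)(C)C)O[C@@H]2C)[C@H]1CC=CC(=O)O1 | intermediate
17 | (S)-{(1S,2S)-2-[(R)-2-hydroxypropanoyl]cyclopropyl}[(2R)-6-oxo-3,6-dihydro-2H-pyran-2-yl]methyl acetate | CC(=O)O[C@@H]([C@H]1C[C@@H]1C(=O)[C@@H](C)O)[C@H]1CC=CC(=O)O1 | intermediate
18 | (E)-3-(3,4-dihydroxyphenyl)prop-2-enoic acid (caffeic acid) | OC(=O)/C=C/c1ccc(O)c(O)c1 | starting material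
19 | (S)-1-[(1S,2S)-2-{(S)-acetoxy[(2R)-6-oxo-3,6-dihydro-2H-pyran-2-yl]methyl}cyclopropyl]-1-oxopropan-2-yl (E)-3-(3,4-dihydroxyphenyl)prop-2-enoate | CC(=O)O[C@@H]([C@H]1C[C@@H]1C(=O)[C@H](C)OC(=O)/C=C/c1ccc(O)c(O)c1)[C@H]1CC=CC(=O)O1 | target

**Step count and risks**
Total steps: 9. Longest linear sequence: 8 (steps 1, 2, 4, 5, 6, 7, 8, 9; step 3 is a one-step side branch).

Most likely to fail, first: step 4 (the proposed new step). The acid may not discriminate the two enantiomers of 8 well enough against the aldehyde's own facial bias, or it may protonate the enol ether of 8. The fallback uses known chemistry and moves the stereocontrol into the reagent. It sets out from 6 and 7: an enantioselective inverse-demand oxa-Diels–Alder reaction catalysed by chloro[2-(adamantan-1-yl)-4-methyl-6-({[(1S,2R)-2-oxido-2,3-dihydro-1H-inden-1-yl]imino}methyl)phenolato]chromium, CrCl(C27H29NO2), a trivalent chromium complex (1–3 mol %, or its mirror image, whichever gives the needed adduct; 4 Å MS, neat 7, rt), gives (2S,4S)-2-ethoxy-4-(4,4,5,5-tetramethyl-1,3,2-dioxaborolan-2-yl)-3,4-dihydro-2H-pyran F1 as a single enantiomer. Heating F1 with 5 in toluene at 45 °C without acid gives borate 9 through the closed chair transition state, and NaHCO3 work-up returns to the route at 10.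

Second: step 5. The carbinol is hindered, and a cyclopropylcarbinyl oxyphosphonium may ionise (ring opening) or be intercepted by the ring oxygen. The fallback inverts C6 by oxidation and reduction instead of SN2. It sets out from 10: Dess–Martin periodinane (NaHCO3, CH2Cl2) gives 1-[(1S,2S)-2-{[(2R,6S)-6-ethoxy-5,6-dihydro-2H-pyran-2-yl]carbonyl}cyclopropyl]propan-1-one F2. Zn(BH4)2 (Et2O, −78 °C) reduces the chelated α-alkoxy ketone faster than the remote ethyl ketone and, under Cram-chelate control, gives the anti alcohol 1-[(1S,2S)-2-{(S)-[(2R,6S)-6-ethoxy-5,6-dihydro-2H-pyran-2-yl](hydroxy)methyl}cyclopropyl]propan-1-one F3. Ac2O, pyridine and DMAP then return to the route at 11.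

Third: step 9. The α-ketol may eliminate or epimerise under Mitsunobu conditions, or the free phenols may interfere. The fallback acylates with retention using a protected acid. It sets out from 15: Shi epoxidation with the enantiomeric ketone (made from L-sorbose; same conditions as step 8) gives (S)-{(1S,2S)-2-[(2R,3S)-2-(tert-butyldimethylsilyloxy)-3-methyloxiran-2-yl]cyclopropyl}[(2R)-6-oxo-3,6-dihydro-2H-pyran-2-yl]methyl acetate F4, which Et3N·3HF collapses to (S)-{(1S,2S)-2-[(S)-2-hydroxypropanoyl]cyclopropyl}[(2R)-6-oxo-3,6-dihydro-2H-pyran-2-yl]methyl acetate F5. Separately, 18 is silylated (TBSCl, imidazole, DMF) to tert-butyldimethylsilyl (E)-3-[3,4-bis(tert-butyldimethylsilyloxy)phenyl]prop-2-enoate F6, whose silyl ester is cleaved (K2CO3, MeOH–H2O) to (E)-3-[3,4-bis(tert-butyldimethylsilyloxy)phenyl]prop-2-enoic acid F7. Steglich coupling of F5 with F7 (EDC·HCl, catalytic DMAP, CH2Cl2, 0 °C) gives (S)-1-[(1S,2S)-2-{(S)-acetoxy[(2R)-6-oxo-3,6-dihydro-2H-pyran-2-yl]methyl}cyclopropyl]-1-oxopropan-2-yl (E)-3-[3,4-bis(tert-butyldimethylsilyloxy)phenyl]prop-2-enoate F8, and HF·pyridine (THF, 0 °C) returns to the route at 19.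

**Further compounds**
F1 | step 4 | (2S,4S)-2-ethoxy-4-(4,4,5,5-tetramethyl-1,3,2-dioxaborolan-2-yl)-3,4-dihydro-2H-pyran, single enantiomer | CCO[C@@H]1C[C@H](B2OC(C)(C)C(C)(C)O2)C=CO1
F2 | step 5 | 1-[(1S,2S)-2-{[(2R,6S)-6-ethoxy-5,6-dihydro-2H-pyran-2-yl]carbonyl}cyclopropyl]propan-1-one | CCC(=O)[C@H]1C[C@@H]1C(=O)[C@H]1C=CC[C@@H](OCC)O1
F3 | step 5 | 1-[(1S,2S)-2-{(S)-[(2R,6S)-6-ethoxy-5,6-dihydro-2H-pyran-2-yl](hydroxy)methyl}cyclopropyl]propan-1-one | O[C@@H]([C@H]1C[C@@H]1C(=O)CC)[C@H]1C=CC[C@@H](OCC)O1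
F4 | step 9 | (S)-{(1S,2S)-2-[(2R,3S)-2-(tert-butyldimethylsilyloxy)-3-methyloxiran-2-yl]cyclopropyl}[(2R)-6-oxo-3,6-dihydro-2H-pyran-2-yl]methyl acetate | CC(=O)O[C@@H]([C@H]1C[C@@H]1[C@]2(O[Si](C)(C)C(C)(C)C)O[C@H]2C)[C@H]1CC=CC(=O)O1
F5 | step 9 | (S)-{(1S,2S)-2-[(S)-2-hydroxypropanoyl]cyclopropyl}[(2R)-6-oxo-3,6-dihydro-2H-pyran-2-yl]methyl acetate | CC(=O)O[C@@H]([C@H]1C[C@@H]1C(=O)[C@H](C)O)[C@H]1CC=CC(=O)O1
F6 | step 9 | tert-butyldimethylsilyl (E)-3-[3,4-bis(tert-butyldimethylsilyloxy)phenyl]prop-2-enoate | CC(C)(C)[Si](C)(C)OC(=O)/C=C/c1ccc(O[Si](C)(C)C(C)(C)C)c(O[Si](C)(C)C(C)(C)C)c1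
F7 | step 9 | (E)-3-[3,4-bis(tert-butyldimethylsilyloxy)phenyl]prop-2-enoic acid | OC(=O)/C=C/c1ccc(O[Si](C)(C)C(C)(C)C)c(O[Si](C)(C)C(C)(C)C)c1
F8 | step 9 | (S)-1-[(1S,2S)-2-{(S)-acetoxy[(2R)-6-oxo-3,6-dihydro-2H-pyran-2-yl]methyl}cyclopropyl]-1-oxopropan-2-yl (E)-3-[3,4-bis(tert-butyldimethylsilyloxy)phenyl]prop-2-enoate | CC(=O)O[C@@H]([C@H]1C[C@@H]1C(=O)[C@H](C)OC(=O)/C=C/c1ccc(O[Si](C)(C)C(C)(C)C)c(O[Si](C)(C)C(C)(C)C)c1)[C@H]1CC=CC(=O)O1
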